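**Plan**
- Retrosynthesis: the two hydroxyls are masked first (ring B OH as OMe, ring A C1–OH as C1–Bpin). Ring A is then cut at C2–C3 and C6–C1 into 3,5-dibromo-2-pyrone (which supplies C3–C6 after loss of CO2) and the alkyne ArO–C≡C–Bpin (which supplies C2 and C1). The alkyne is taken back through its C–B bond and the O-bound two-carbon unit to tribromoguaiacol.
- Enabling feature: ring A carries Br on C3 and C5 with C4–H between them and C6–H beside, which is the C3–C6 array of 3,5-dibromo-2-pyrone. Its two adjacent oxygenated carbons, C1 (OH) and C2 (O-aryl), remain as a two-carbon aryloxy alkynylboronate.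
- Forward order: ring B is present from the start (tribromination of guaiacol). Its phenol oxygen is vinylated, the vinyl group is raised to the alkyne by bromination/double dehydrobromination and borylated. Ring A is closed last by [4+2] cycloaddition/CO2 extrusion, then C–B is oxidised to C–OH and the methyl ether is cleaved.
- Stereochemistry: none to set. The target has no stereocentre; the only stereocentres on the route (the dibromoethyl ether carbon and the cycloadduct bridgeheads) are transient.

Key step: step 6

Assumption: the tetra-ortho-substituted diaryl ether axis (Br/OH against Br/OH) is taken as freely rotating, so the target is achiral and no enantiocontrol is required.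

**Route**

Step 1
Reactants: 1 guaiacol (2-methoxyphenol)
Product: 2 2,3,4-tribromo-6-methoxyphenol (4,5,6-tribromoguaiacol)
Conditions: Br2 (3.2 equiv), AcOH, 20 → 50 °C
Reagents that add atoms: bromine, BrBr
Why: Electrophilic aromatic bromination; the free OH directs to its para and ortho positions and the OMe to its para position, while the remaining site (ortho to OMe only, flanked by Br) should stay unsubstituted.

Step 2
Reactants: 2 2,3,4-tribromo-6-methoxyphenol; 3 2,4,6-trivinylcyclotriboroxane–pyridine complex
Product: 4 1,2,3-tribromo-4-(ethenyloxy)-5-methoxybenzene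
Conditions: 3 (0.7 equiv), Cu(OAc)2 (1.0 equiv), pyridine (10 equiv), 4 Å MS, CH2Cl2, air, 25 °C
Reagents that add atoms: none
Why: Chan–Lam O-vinylation of a phenol with a vinylboron reagent; copper(II) at room temperature should leave the aryl C–Br bonds alone, and acidic phenols are good partners in this coupling.

Step 3
Reactants: 4 1,2,3-tribromo-4-(ethenyloxy)-5-methoxybenzene
Product: 6 1,2,3-tribromo-4-{[(Z)-2-bromoethenyl]oxy}-5-methoxybenzene, via 1,2-dibromoethyl ether 5 (not isolated)
Conditions: Br2 (1.0 equiv), CH2Cl2, −78 °C; then i-Pr2NEt (2.5 equiv), −78 → 40 °C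
Reagents that add atoms: bromine, BrBr
Why: Bromine addition to the enol ether followed by amine-promoted dehydrobromination of the α-bromo ether, the classical route to 2-bromovinyl ethers (Z isomer expected to predominate); the deactivated ring should not compete for bromine at −78 °C, and any E or 1-bromovinyl isomer would converge on the same alkyne in step 4.

Step 4
Reactants: 6 1,2,3-tribromo-4-{[(Z)-2-bromoethenyl]oxy}-5-methoxybenzene; 7 2-isopropoxy-4,4,5,5-tetramethyl-1,3,2-dioxaborolane
Product: 11 2-[(2,3,4-tribromo-6-methoxyphenoxy)ethynyl]-4,4,5,5-tetramethyl-1,3,2-dioxaborolane, via terminal ynol ether 8 (not isolated), via lithium aryloxyacetylide 9 (not isolated), via lithium alkynylborate 10 (not isolated)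
Conditions: LiHMDS (2.1 equiv), THF, −78 → −20 °C; 7 (1.1 equiv), −78 °C; HCl in Et2O (1.1 equiv), −78 → 20 °C; filtration under Ar, no aqueous work-up
Reagents that add atoms: none
Why: anti-Elimination of HBr from the (Z)-2-bromovinyl ether by a lithium amide and deprotonation of the resulting alkyne is the standard entry to metalated ynol ethers, and trapping a lithium acetylide with the isopropoxy pinacolborate followed by anhydrous HCl is the standard alkynylboronate synthesis; a silylamide is chosen because it neither exchanges nor metalates the tribromoarene as an alkyllithium would.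

Step 5
Reactants: 12 coumalic acid (2-oxo-2H-pyran-5-carboxylic acid)
Product: 13 3,5-dibromo-2H-pyran-2-one
Conditions: NBS (2.5 equiv), LiOAc (cat.), MeCN–H2O (10:1), 25 °C
Reagents that add atoms: N-bromosuccinimide, O=C1CCC(=O)N1Br
Why: Known bromodecarboxylation of the pyrone-5-carboxylic acid (ipso-bromination with loss of CO2) together with electrophilic bromination at C3, the nucleophilic α-position of the pyrone.

Step 6
Reactants: 11 2-[(2,3,4-tribromo-6-methoxyphenoxy)ethynyl]-4,4,5,5-tetramethyl-1,3,2-dioxaborolane; 13 3,5-dibromo-2H-pyran-2-one
Product: 15 2-[3,5-dibromo-2-(2,3,4-tribromo-6-methoxyphenoxy)phenyl]-4,4,5,5-tetramethyl-1,3,2-dioxaborolane, via bicyclic lactone cycloadduct 14 (not isolated)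
Conditions: 13 (1.5 equiv), mesitylene, 4 Å MS, 140 °C, sealed tube, Ar
Reagents that add atoms: none
Why: Proposed new method: the ambiphilic, electron-poor diene 13 should add the push–pull alkyne 11 across C3 and C6 in a concerted, asynchronous [4+2] cycloaddition to the bridged lactone 14, which at this temperature expels CO2 by retro-[4+2] and so delivers the benzene ring directly. The closest known reaction types are the cycloaddition–decarboxylation of 2-pyrones with alkynylboronates to arylboronates and the cycloadditions of 3,5-dibromo-2-pyrone with enol ethers, in which the oxygen-bearing dienophile carbon ends up next to the brominated bridgehead; an aryloxy-substituted alkynylboronate has not been used as the two-carbon partner. Ring A is closed intermolecularly as a six-membered carbocycle from four pyrone carbons and two alkyne carbons (new bonds pyrone C3–C(OAr) and pyrone C6–C(B)) and is aromatised by extrusion, so no oxidation is needed. No stereocentre has to be controlled, because the two bridgehead centres of racemic 14 become sp2 when CO2 leaves. The step needs a single orientation, aryloxy carbon on C3 and boron carbon on C6: the oxygen lone pair and the vacant boron orbital polarise the triple bond in the same sense, making the boron-bearing carbon the nucleophilic terminus that bonds first to the electrophilic C6, and the bulky Bpin group is thereby placed beside C6–H and away from C3–Br. The aryl bromides, methyl ether and pinacol ester should be inert to heat in a hydrocarbon solvent, and an aryl ynol ether has no β-C–H for retro-ene loss of a ketene.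

Step 7
Reactants: 15 2-[3,5-dibromo-2-(2,3,4-tribromo-6-methoxyphenoxy)phenyl]-4,4,5,5-tetramethyl-1,3,2-dioxaborolane
Product: 16 3,5-dibromo-2-(2,3,4-tribromo-6-methoxyphenoxy)phenol
Conditions: 30% aq H2O2, 1 M NaOH, THF, 0 °C; then aq NH4Cl
Reagents that add atoms: hydrogen peroxide, OO
Why: Hydroperoxide oxidation of an arylboronic ester (1,2-aryl shift from boron to oxygen, then borate hydrolysis); the reaction is kept cold and short so that the new ortho-phenoxide does not displace an ortho-bromine of the other ring.

Step 8
Reactants: 16 3,5-dibromo-2-(2,3,4-tribromo-6-methoxyphenoxy)phenol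
Product: 17 3,4,5-tribromo-2-(2,4-dibromo-6-hydroxyphenoxy)phenol (target)
Conditions: BBr3 (4 equiv), CH2Cl2, −78 → 20 °C; then H2O
Reagents that add atoms: none
Why: Boron tribromide demethylation of an aryl methyl ether; bromide attacks only the methyl carbon, and the diaryl ether and aryl bromides should be inert.

**Compound list**
1 | guaiacol (2-methoxyphenol) | COc1ccccc1O | starting material
2 | 2,3,4-tribromo-6-methoxyphenol | COc1cc(Br)c(Br)c(Br)c1O | intermediate
3 | 2,4,6-trivinylcyclotriboroxane–pyridine complex | C=CB1OB(C=C)OB(C=C)O1.c1ccncc1 | starting material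
4 | 1,2,3-tribromo-4-(ethenyloxy)-5-methoxybenzene | COc1cc(Br)c(Br)c(Br)c1OC=C | intermediate
5 | 1,2,3-tribromo-4-(1,2-dibromoethoxy)-5-methoxybenzene (racemic) | COc1cc(Br)c(Br)c(Br)c1OC(Br)CBr | intermediate (not isolated)
6 | 1,2,3-tribromo-4-{[(Z)-2-bromoethenyl]oxy}-5-methoxybenzene | COc1cc(Br)c(Br)c(Br)c1O/C=C\Br | intermediate
7 | 2-isopropoxy-4,4,5,5-tetramethyl-1,3,2-dioxaborolane | CC(C)OB1OC(C)(C)C(C)(C)O1 | starting material
8 | 1,2,3-tribromo-4-(ethynyloxy)-5-methoxybenzene | COc1cc(Br)c(Br)c(Br)c1OC#C | intermediate (not isolated)
9 | lithium (2,3,4-tribromo-6-methoxyphenoxy)acetylide | [Li]C#COc1c(OC)cc(Br)c(Br)c1Br | intermediate (not isolated)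
10 | lithium [(2,3,4-tribromo-6-methoxyphenoxy)ethynyl](isopropoxy)(pinacolato)borate | [Li+].CC(C)O[B-]1(C#COc2c(OC)cc(Br)c(Br)c2Br)OC(C)(C)C(C)(C)O1 | intermediate (not isolated)
11 | 2-[(2,3,4-tribromo-6-methoxyphenoxy)ethynyl]-4,4,5,5-tetramethyl-1,3,2-dioxaborolane | COc1cc(Br)c(Br)c(Br)c1OC#CB1OC(C)(C)C(C)(C)O1 | intermediate
12 | coumalic acid | O=C(O)c1ccc(=O)oc1 | starting material
13 | 3,5-dibromo-2H-pyran-2-one | O=c1occ(Br)cc1Br | intermediate
14 | 4,7-dibromo-5-(2,3,4-tribromo-6-methoxyphenoxy)-6-(pinacolboryl)-2-oxabicyclo[2.2.2]octa-5,7-dien-3-one (racemic) | O=C1OC2C(Br)=CC1(Br)C(Oc3c(OC)cc(Br)c(Br)c3Br)=C2B4OC(C)(C)C(C)(C)O4 | intermediate (not isolated)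
15 | 2-[3,5-dibromo-2-(2,3,4-tribromo-6-methoxyphenoxy)phenyl]-4,4,5,5-tetramethyl-1,3,2-dioxaborolane | COc1cc(Br)c(Br)c(Br)c1Oc1c(B2OC(C)(C)C(C)(C)O2)cc(Br)cc1Br | intermediate
16 | 3,5-dibromo-2-(2,3,4-tribromo-6-methoxyphenoxy)phenol | COc1cc(Br)c(Br)c(Br)c1Oc1c(O)cc(Br)cc1Br | intermediate
17 | 3,4,5-tribromo-2-(2,4-dibromo-6-hydroxyphenoxy)phenol | Oc1cc(Br)cc(Br)c1Oc1c(O)cc(Br)c(Br)c1Br | target

**Step count**
Total steps: 8. Longest linear sequence: 7 (steps 1–4 and 6–8 from guaiacol); step 5 is a one-step branch.

**Steps most likely to fail**

Step 6 (proposed new method). The cycloaddition may be slower than thermal decay of the ynol ether boronate (oligomerisation, hydrolytic loss of boron), or bond formation may take the opposite orientation and place boron beside C3–Br. The fallback uses known chemistry and sets out from 2. Nucleophilic aromatic substitution of the phenoxide of 2 on commercial 3,5-dibromo-2-fluorobenzaldehyde (K2CO3, DMAc, 100 °C; the formyl group activates the ortho fluorine) would give 3,5-dibromo-2-(2,3,4-tribromo-6-methoxyphenoxy)benzaldehyde F1. Baeyer–Villiger oxidation with mCPBA in CH2Cl2 would give 3,5-dibromo-2-(2,3,4-tribromo-6-methoxyphenoxy)phenyl formate F2, and methanolysis (K2CO3, MeOH) would return to the route at phenol 16. Ring A then comes from a preformed benzene, and the diaryl ether bond is made by substitution rather than cycloaddition.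

Step 4. The amide base may expel the hindered aryloxide instead of bromide, and acid release of the boronate from the ate complex may add HCl across the acid-sensitive ynol ether or strip boron. The fallback sets out from 6 and separates the two events. Potassium tert-butoxide (THF, −40 → 0 °C) would carry out the elimination only as far as the neutral terminal ynol ether 8, which is isolated this time by filtration through basic alumina and kept in solution. A base- and acid-free catalytic dehydrogenative C–H borylation of the terminal alkyne with pinacolborane (iridium pincer or copper–carbene catalyst, 25 °C) would then give 11, where the route is rejoined.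

Step 2. Transmetalation and C–O bond formation at copper may stall for a phenol flanked by Br and OMe, leaving 2 unconverted or oxidatively degraded. The fallback sets out from 2. Alkylation with excess 1,2-dibromoethane (K2CO3, MeCN, reflux) would give 1,2,3-tribromo-4-(2-bromoethoxy)-5-methoxybenzene F3, and E2 elimination with potassium tert-butoxide (THF, 0 °C) would return to the route at vinyl ether 4.

**Further compounds**
F1 | step 6 | 3,5-dibromo-2-(2,3,4-tribromo-6-methoxyphenoxy)benzaldehyde | COc1cc(Br)c(Br)c(Br)c1Oc1c(C=O)cc(Br)cc1Br
F2 | step 6 | 3,5-dibromo-2-(2,3,4-tribromo-6-methoxyphenoxy)phenyl formate | COc1cc(Br)c(Br)c(Br)c1Oc1c(OC=O)cc(Br)cc1Br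
F0 | step 4 | none | none
F3 | step 2 | 1,2,3-tribromo-4-(2-bromoethoxy)-5-methoxybenzene | COc1cc(Br)c(Br)c(Br)c1OCCBr
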